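**Retrosynthetic overview**

1. Ring numbering: C1 (C=O), C2 (bears CH2OH), C3 (=CH), C4 (CH2), C5 (quaternary: CH3 and the pentenyl hydroperoxide chain), C6 (enol ester arm), C7 (acetonyl). The strategy rests on C2, its hydroxymethyl carbon and C3 being an acrylate-type two-carbon unit between the C1 carbonyl and C4, so the cycloheptenone is a cyclopentanone (C1, C4, C5, C6, C7) enlarged by two carbons.
2. Late disconnections: tertiary allylic hydroperoxide ⇒ singlet-oxygen ene reaction of a 4-methylpent-3-enyl chain; (E)-enol senecioate ⇒ C6–CH2CHO; acetonyl ⇒ C7-allyl (Wacker); C2–CH2OH ⇒ C2–CO2Me.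
3. Key disconnection: 2-carbomethoxycyclohept-2-enone ⇒ C1=C4 trimethylsilyl enol ether of the cyclopentanone + methyl propiolate (C4–C3 and C1–C2 by (2+2) cycloaddition, then cleavage of C1–C4).
4. Enol ether ⇒ homoprenyl cuprate addition anti to the C6 arm of a (4S,5S)-5-allyl-3-methyl-4-(2-silyloxyethyl)cyclopent-2-enone; enone ⇒ (R)-2-methylcyclopent-2-enol by Johnson–Claisen rearrangement (sets C6), allylic oxidation and α′-allylation (sets C7).
5. Ring order: the cyclopentene ring comes with the starting material; the cyclobutene of a bicyclo[3.2.0]heptene is formed and opened in the same step, which gives the seven-membered ring.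

Key step: step 8

Assumption: keto ester 18 is drawn as its conjugated keto tautomer; it may equilibrate with its 1,3-dienol form, so step 9 is chosen to convert either tautomer into the same silyl dienol ether.

**Route**

Step 1
Reactants: 1 2-methylcyclopent-2-en-1-one
Product: 2 (R)-2-methylcyclopent-2-en-1-ol
Conditions: (S)-Me-CBS (10 mol%), BH3·SMe2, THF, −20 °C; MeOH
Reagents that add atoms: none
Why: Corey–Bakshi–Shibata reduction; with the methyl-substituted alkene arm acting as the large group, the (S)-catalyst should deliver hydride to give the (R)-carbinol, whose configuration is later relayed to C6.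

Step 2
Reactants: 2 (R)-2-methylcyclopent-2-en-1-ol; 3 triethyl orthoacetate
Product: 5 ethyl 2-[(1R)-2-methylcyclopent-2-en-1-yl]acetate, via ketene acetal 4 (not isolated)
Conditions: MeC(OEt)3 (excess), EtCO2H (cat.), 140 °C, −EtOH
Reagents that add atoms: triethyl orthoacetate (3), CC(OCC)(OCC)OCC
Why: Johnson–Claisen rearrangement; the ketene acetal rearranges suprafacially, so the CH2CO2Et group arrives at the former alkene CH on the face that carried the C–O bond, which transfers the carbinol configuration to the future C6 and moves the double bond to the future C4=C5.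

Step 3
Reactants: 5 ethyl 2-[(1R)-2-methylcyclopent-2-en-1-yl]acetate
Product: 6 2-[(1R)-2-methylcyclopent-2-en-1-yl]ethan-1-ol
Conditions: LiAlH4, Et2O, 0 °C
Reagents that add atoms: none
Why: Hydride reduction of the ester to the primary alcohol; the trisubstituted alkene and the stereocentre are inert.

Step 4
Reactants: 6 2-[(1R)-2-methylcyclopent-2-en-1-yl]ethan-1-ol
Product: 7 tert-butyl(dimethyl){2-[(1R)-2-methylcyclopent-2-en-1-yl]ethoxy}silane
Conditions: TBSCl, imidazole, CH2Cl2, rt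
Reagents that add atoms: tert-butyldimethylsilyl chloride, CC(C)(C)[Si](C)(C)Cl
Why: Silylation of the primary alcohol; the TBS ether tolerates base, cuprate, catalytic silyl Lewis acid and hydride and can later be removed beside a TBDPS ether.

Step 5
Reactants: 7 tert-butyl(dimethyl){2-[(1R)-2-methylcyclopent-2-en-1-yl]ethoxy}silane
Product: 8 (4S)-4-[2-(tert-butyldimethylsilyloxy)ethyl]-3-methylcyclopent-2-en-1-one
Conditions: CrO3, 3,5-dimethylpyrazole, CH2Cl2, −20 °C
Reagents that add atoms: chromium trioxide, O=[Cr](=O)=O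
Why: Allylic oxidation with the chromium trioxide–dimethylpyrazole complex turns the ring CH2 next to the alkene CH into the enone carbonyl (future C1) without touching C6; attack at the tertiary allylic C–H would give a transposed enone as a by-product to be removed.

Step 6
Reactants: 8 (4S)-4-[2-(tert-butyldimethylsilyloxy)ethyl]-3-methylcyclopent-2-en-1-one; 9 allyl bromide
Product: 11 (4S,5S)-4-[2-(tert-butyldimethylsilyloxy)ethyl]-3-methyl-5-(prop-2-en-1-yl)cyclopent-2-en-1-one, via lithium enolate 10 (not isolated)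
Conditions: LDA, THF, −78 °C; allyl bromide, DMPU, −78 → −30 °C
Reagents that add atoms: allyl bromide (9), C=CCBr
Why: Kinetic deprotonation at the α′-CH2 gives the cross-conjugated enolate, and enolate alkylation anti to the adjacent C6 side chain should set C7 trans to it, which is also the thermodynamically favoured arrangement.

Step 7
Reactants: 11 (4S,5S)-4-[2-(tert-butyldimethylsilyloxy)ethyl]-3-methyl-5-(prop-2-en-1-yl)cyclopent-2-en-1-one; 12 5-bromo-2-methylpent-2-ene
Product: 14 (3R,4S,5S)-4-[2-(tert-butyldimethylsilyloxy)ethyl]-3-methyl-3-(4-methylpent-3-en-1-yl)-5-(prop-2-en-1-yl)-1-(trimethylsilyloxy)cyclopent-1-ene, via Grignard reagent 13 (not isolated)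
Conditions: Mg, THF (12 → 13); CuBr·SMe2 (20 mol%), TMSCl, HMPA, THF, −78 → −40 °C; Et3N, cold NaHCO3
Reagents that add atoms: 5-bromo-2-methylpent-2-ene (12), CC(C)=CCCBr; chlorotrimethylsilane, C[Si](C)(C)Cl
Why: Copper-catalysed conjugate addition of the Grignard reagent accelerated by TMSCl; the nucleophile should add to the β-carbon anti to the adjacent C6 side chain, which sets the quaternary C5 (methyl cis to the C6 arm), and O-silylation of the resulting enolate fixes the enol ether regiospecifically as C1=C4.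

Step 8
Reactants: 14 (3R,4S,5S)-4-[2-(tert-butyldimethylsilyloxy)ethyl]-3-methyl-3-(4-methylpent-3-en-1-yl)-5-(prop-2-en-1-yl)-1-(trimethylsilyloxy)cyclopent-1-ene; 15 methyl propiolate
Product: 18 methyl (4S,5S,6S)-5-[2-(tert-butyldimethylsilyloxy)ethyl]-4-methyl-4-(4-methylpent-3-en-1-yl)-7-oxo-6-(prop-2-en-1-yl)cyclohept-1-ene-1-carboxylate, via siloxycyclobutene 16 (not isolated), via ammonium dienolate 17 (not isolated)
Conditions: 15 (1.5 equiv), Tf2NH (5 mol%), CH2Cl2, −78 °C; Et3N (10 mol%), evaporate volatiles; TBAF (1.05 equiv), THF, −78 °C; AcOH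
Reagents that add atoms: methyl propiolate (15), COC(=O)C#C
Why: Mukaiyama–Michael-type attack of the enol-ether carbon C4 on the β-carbon of the silyl-activated propiolate (the silyl triflimide formed from Tf2NH and 14 is the working Lewis acid) forms C4–C3, and the allenoate carbon then closes onto the silyloxocarbenium carbon C1 (4-exo-trig) to form C1–C2 and the cyclobutene of 16, a stepwise (2+2) cycloaddition known for silyl enol ethers of cyclic ketones with propiolates. Fluoride then removes the tertiary trimethylsilyl group and the cyclobutenoxide opens at the C1–C4 bond in a charge-accelerated vinylogous retro-aldol fragmentation (related to the enamine–acetylenic ester ring enlargement), so the seven-membered ring arises by expansion of the bicyclo[3.2.0]heptene and not by a separate closure, giving dienolate 17 and, on protonation, 18. No stereocentre is created in the product: the two ring-fusion centres of 16 are erased on opening, and C5, C6 and C7 are spectators. The step needs the ester on C2 and the CH on C3, which the polarity of enol ether and ynoate secures; it needs the enol ether to react before the allyl and homoprenyl alkenes, which its far higher nucleophilicity at −78 °C secures; and it needs ring closure of the zwitterion to outrun silyl transfer to an open-chain adduct, for which the low temperature and the intramolecular ion-pair collapse are relied on. The hindrance of C4 next to the quaternary C5 is the main uncertainty.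

Step 9
Reactants: 18 methyl (4S,5S,6S)-5-[2-(tert-butyldimethylsilyloxy)ethyl]-4-methyl-4-(4-methylpent-3-en-1-yl)-7-oxo-6-(prop-2-en-1-yl)cyclohept-1-ene-1-carboxylate
Product: 19 methyl (3S,4S,5S)-4-[2-(tert-butyldimethylsilyloxy)ethyl]-5-methyl-5-(4-methylpent-3-en-1-yl)-3-(prop-2-en-1-yl)-2-(triethylsilyloxy)cyclohepta-1,6-diene-1-carboxylate
Conditions: TESCl, DBU (added last), CH2Cl2, −78 → 0 °C
Reagents that add atoms: chlorotriethylsilane, CC[Si](CC)(CC)Cl
Why: Silyl enol ether formation from a β-dicarbonyl compound; DBU deprotonates either tautomer (at the doubly activated C4–H or at the enol O–H) to the same dienolate, and O-silylation gives the push–pull silyl dienol ether that masks the C1 ketone for the hydride step.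

Step 10
Reactants: 19 methyl (3S,4S,5S)-4-[2-(tert-butyldimethylsilyloxy)ethyl]-5-methyl-5-(4-methylpent-3-en-1-yl)-3-(prop-2-en-1-yl)-2-(triethylsilyloxy)cyclohepta-1,6-diene-1-carboxylate
Product: 20 [(3S,4S,5S)-4-[2-(tert-butyldimethylsilyloxy)ethyl]-5-methyl-5-(4-methylpent-3-en-1-yl)-3-(prop-2-en-1-yl)-2-(triethylsilyloxy)cyclohepta-1,6-dien-1-yl]methanol
Conditions: DIBAL-H, CH2Cl2, −78 °C; Rochelle salt
Reagents that add atoms: none
Why: DIBAL-H 1,2-reduction of the β-silyloxy enoate to the allylic alcohol while the ketone stays masked as its silyl enol ether; the acid-sensitive product is taken on after a neutral tartrate work-up.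

Step 11
Reactants: 20 [(3S,4S,5S)-4-[2-(tert-butyldimethylsilyloxy)ethyl]-5-methyl-5-(4-methylpent-3-en-1-yl)-3-(prop-2-en-1-yl)-2-(triethylsilyloxy)cyclohepta-1,6-dien-1-yl]methanol
Product: 21 (5S,6S,7S)-6-[2-(tert-butyldimethylsilyloxy)ethyl]-2-(hydroxymethyl)-5-methyl-5-(4-methylpent-3-en-1-yl)-7-(prop-2-en-1-yl)cyclohept-2-en-1-one
Conditions: TBAF, AcOH, THF, −20 °C; then DBU (0.3 equiv), 0 °C → rt
Reagents that add atoms: none
Why: Buffered fluoride cleaves the silyl enol ether far faster than the alkyl TBS ether, and DBU-catalysed alkene isomerisation moves the C3=C4 double bond into the conjugated, trisubstituted C2=C3 position, the free hydroxyl being too poor a leaving group for vinylogous β-elimination under these conditions.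

Step 12
Reactants: 21 (5S,6S,7S)-6-[2-(tert-butyldimethylsilyloxy)ethyl]-2-(hydroxymethyl)-5-methyl-5-(4-methylpent-3-en-1-yl)-7-(prop-2-en-1-yl)cyclohept-2-en-1-one
Product: 22 (5S,6S,7S)-6-[2-(tert-butyldimethylsilyloxy)ethyl]-2-[(tert-butyldiphenylsilyloxy)methyl]-5-methyl-5-(4-methylpent-3-en-1-yl)-7-(prop-2-en-1-yl)cyclohept-2-en-1-one
Conditions: TBDPSCl, imidazole, CH2Cl2, 0 °C → rt
Reagents that add atoms: tert-butyl(chloro)diphenylsilane, CC(C)(C)[Si](Cl)(c1ccccc1)c1ccccc1
Why: Silylation of the primary allylic alcohol; the TBDPS ether is much more acid-stable than the TBS ether, which makes step 14 possible.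

Step 13
Reactants: 22 (5S,6S,7S)-6-[2-(tert-butyldimethylsilyloxy)ethyl]-2-[(tert-butyldiphenylsilyloxy)methyl]-5-methyl-5-(4-methylpent-3-en-1-yl)-7-(prop-2-en-1-yl)cyclohept-2-en-1-one
Product: 23 (5S,6S,7S)-6-[2-(tert-butyldimethylsilyloxy)ethyl]-2-[(tert-butyldiphenylsilyloxy)methyl]-5-methyl-5-(4-methylpent-3-en-1-yl)-7-(2-oxopropyl)cyclohept-2-en-1-one
Conditions: PdCl2 (15 mol%), CuCl, O2 (1 atm), DMF/H2O 7:1, rt
Reagents that add atoms: water, O
Why: Tsuji–Wacker oxidation; Markovnikov oxypalladation of the monosubstituted alkene and β-hydride elimination give the methyl ketone, while the trisubstituted alkene and the enone do not react under these conditions.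

Step 14
Reactants: 23 (5S,6S,7S)-6-[2-(tert-butyldimethylsilyloxy)ethyl]-2-[(tert-butyldiphenylsilyloxy)methyl]-5-methyl-5-(4-methylpent-3-en-1-yl)-7-(2-oxopropyl)cyclohept-2-en-1-one
Product: 24 (5S,6S,7S)-2-[(tert-butyldiphenylsilyloxy)methyl]-6-(2-hydroxyethyl)-5-methyl-5-(4-methylpent-3-en-1-yl)-7-(2-oxopropyl)cyclohept-2-en-1-one
Conditions: CSA (10 mol%), MeOH/CH2Cl2, 0 °C
Reagents that add atoms: none
Why: Selective silyl ether cleavage; acid-catalysed methanolysis removes the primary alkyl TBS ether much faster than the TBDPS ether.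

Step 15
Reactants: 24 (5S,6S,7S)-2-[(tert-butyldiphenylsilyloxy)methyl]-6-(2-hydroxyethyl)-5-methyl-5-(4-methylpent-3-en-1-yl)-7-(2-oxopropyl)cyclohept-2-en-1-one
Product: 25 (5S,6S,7S)-2-[(tert-butyldiphenylsilyloxy)methyl]-5-methyl-5-(4-methylpent-3-en-1-yl)-6-(2-oxoethyl)-7-(2-oxopropyl)cyclohept-2-en-1-one
Conditions: Dess–Martin periodinane, NaHCO3, CH2Cl2, 0 °C → rt
Reagents that add atoms: none
Why: Dess–Martin oxidation of the primary alcohol to the aldehyde under buffered, non-enolising conditions.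

Step 16
Reactants: 25 (5S,6S,7S)-2-[(tert-butyldiphenylsilyloxy)methyl]-5-methyl-5-(4-methylpent-3-en-1-yl)-6-(2-oxoethyl)-7-(2-oxopropyl)cyclohept-2-en-1-one; 26 3-methylbut-2-enoic acid
Product: 28 (E)-2-[(1S,2S,7S)-5-[(tert-butyldiphenylsilyloxy)methyl]-2-methyl-2-(4-methylpent-3-en-1-yl)-6-oxo-7-(2-oxopropyl)cyclohept-4-en-1-yl]ethenyl 3-methylbut-2-enoate, via senecioic anhydride 27 (not isolated)
Conditions: 26, DCC, CH2Cl2, 0 °C → rt (→ 27); then 25, Et3N, DMAP, rt
Reagents that add atoms: 3-methylbut-2-enoic acid (26), CC(C)=CC(=O)O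
Why: Enol ester formation by DMAP-catalysed O-acylation of the aldehyde enol(ate) with the anhydride made in the flask; the aldehyde is enolised far more readily than the two ketones under amine base, and the (E)-enol ester is expected as the main isomer, the (Z)-isomer being removed by chromatography.

Step 17
Reactants: 28 (E)-2-[(1S,2S,7S)-5-[(tert-butyldiphenylsilyloxy)methyl]-2-methyl-2-(4-methylpent-3-en-1-yl)-6-oxo-7-(2-oxopropyl)cyclohept-4-en-1-yl]ethenyl 3-methylbut-2-enoate
Product: 29 (E)-2-[(1S,2S,7S)-5-(hydroxymethyl)-2-methyl-2-(4-methylpent-3-en-1-yl)-6-oxo-7-(2-oxopropyl)cyclohept-4-en-1-yl]ethenyl 3-methylbut-2-enoate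
Conditions: HF·pyridine, pyridine, THF, 0 °C → rt
Reagents that add atoms: none
Why: Fluoride-mediated cleavage of the TBDPS ether with pyridine-buffered HF·pyridine, which is acidic enough to spare the enol ester and the senecioate.

Step 18
Reactants: 29 (E)-2-[(1S,2S,7S)-5-(hydroxymethyl)-2-methyl-2-(4-methylpent-3-en-1-yl)-6-oxo-7-(2-oxopropyl)cyclohept-4-en-1-yl]ethenyl 3-methylbut-2-enoate
Product: 30 (E)-2-[(1S,2S,7S)-2-[(E)-4-hydroperoxy-4-methylpent-2-en-1-yl]-5-(hydroxymethyl)-2-methyl-6-oxo-7-(2-oxopropyl)cyclohept-4-en-1-yl]ethenyl 3-methylbut-2-enoate (target)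
Conditions: O2, tetraphenylporphyrin (cat.), visible light, CH2Cl2, −20 °C
Reagents that add atoms: dioxygen, O=O
Why: Schenck ene reaction of singlet oxygen with the only electron-rich trisubstituted alkene; oxygen adds to the dimethyl-substituted carbon with abstraction of an allylic CH2 hydrogen to give the tertiary hydroperoxide and the (E)-alkene, whereas abstraction from a methyl group gives the secondary hydroperoxide regioisomer that has to be separated, and the enone, enol ester and senecioate alkenes are electron-poor and react much more slowly.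

**Compound list**

1 | 2-methylcyclopent-2-en-1-one | CC1=CCCC1=O | starting material
2 | (R)-2-methylcyclopent-2-en-1-ol | CC1=CCC[C@H]1O | intermediate
3 | triethyl orthoacetate | CC(OCC)(OCC)OCC | starting material
4 | ketene acetal, 1-ethoxy-1-{[(1R)-2-methylcyclopent-2-en-1-yl]oxy}ethene | C=C(OCC)O[C@H]1C(C)=CCC1 | intermediate
5 | ethyl 2-[(1R)-2-methylcyclopent-2-en-1-yl]acetate | CC1=CCC[C@@H]1CC(=O)OCC | intermediate
6 | 2-[(1R)-2-methylcyclopent-2-en-1-yl]ethan-1-ol | CC1=CCC[C@@H]1CCO | intermediate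
7 | tert-butyl(dimethyl){2-[(1R)-2-methylcyclopent-2-en-1-yl]ethoxy}silane | CC1=CCC[C@@H]1CCO[Si](C)(C)C(C)(C)C | intermediate
8 | (4S)-4-[2-(tert-butyldimethylsilyloxy)ethyl]-3-methylcyclopent-2-en-1-one | O=C1C=C(C)[C@@H](CCO[Si](C)(C)C(C)(C)C)C1 | intermediate
9 | allyl bromide | C=CCBr | starting material
10 | lithium (3S)-3-[2-(tert-butyldimethylsilyloxy)ethyl]-4-methylcyclopenta-1,4-dien-1-olate (α′-enolate of 8) | [Li]OC1=C[C@H](CCO[Si](C)(C)C(C)(C)C)C(C)=C1 | intermediate
11 | (4S,5S)-4-[2-(tert-butyldimethylsilyloxy)ethyl]-3-methyl-5-(prop-2-en-1-yl)cyclopent-2-en-1-one | O=C1C=C(C)[C@@H](CCO[Si](C)(C)C(C)(C)C)[C@@H]1CC=C | intermediate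
12 | 5-bromo-2-methylpent-2-ene | CC(C)=CCCBr | starting material
13 | (4-methylpent-3-en-1-yl)magnesium bromide | CC(C)=CCC[Mg]Br | intermediate
14 | (3R,4S,5S)-4-[2-(tert-butyldimethylsilyloxy)ethyl]-3-methyl-3-(4-methylpent-3-en-1-yl)-5-(prop-2-en-1-yl)-1-(trimethylsilyloxy)cyclopent-1-ene (C1=C4 enol ether; methyl cis to the C6 arm, allyl trans to it) | C[Si](C)(C)OC1=C[C@](C)(CCC=C(C)C)[C@@H](CCO[Si](C)(C)C(C)(C)C)[C@@H]1CC=C | intermediate
15 | methyl propiolate | COC(=O)C#C | starting material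
16 | methyl 2-allyl-3-[2-(tert-butyldimethylsilyloxy)ethyl]-4-methyl-4-(4-methylpent-3-en-1-yl)-1-(trimethylsilyloxy)bicyclo[3.2.0]hept-6-ene-7-carboxylate (cis-fused; either ring-fusion diastereomer; other centres as in 14) | COC(=O)C1=CC2C1(O[Si](C)(C)C)[C@@H](CC=C)[C@H](CCO[Si](C)(C)C(C)(C)C)[C@@]2(C)CCC=C(C)C | intermediate
17 | tetrabutylammonium dienolate of 18 (O–C1=C2(CO2Me)–C3=C4) | COC(=O)C1=C([O-])[C@@H](CC=C)[C@H](CCO[Si](C)(C)C(C)(C)C)[C@@](C)(CCC=C(C)C)C=C1.CCCC[N+](CCCC)(CCCC)CCCC | intermediate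
18 | methyl (4S,5S,6S)-5-[2-(tert-butyldimethylsilyloxy)ethyl]-4-methyl-4-(4-methylpent-3-en-1-yl)-7-oxo-6-(prop-2-en-1-yl)cyclohept-1-ene-1-carboxylate | COC(=O)C1=CC[C@](C)(CCC=C(C)C)[C@@H](CCO[Si](C)(C)C(C)(C)C)[C@H](CC=C)C1=O | intermediate
19 | methyl (3S,4S,5S)-4-[2-(tert-butyldimethylsilyloxy)ethyl]-5-methyl-5-(4-methylpent-3-en-1-yl)-3-(prop-2-en-1-yl)-2-(triethylsilyloxy)cyclohepta-1,6-diene-1-carboxylate | COC(=O)C1=C(O[Si](CC)(CC)CC)[C@@H](CC=C)[C@H](CCO[Si](C)(C)C(C)(C)C)[C@@](C)(CCC=C(C)C)C=C1 | intermediate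
20 | [(3S,4S,5S)-4-[2-(tert-butyldimethylsilyloxy)ethyl]-5-methyl-5-(4-methylpent-3-en-1-yl)-3-(prop-2-en-1-yl)-2-(triethylsilyloxy)cyclohepta-1,6-dien-1-yl]methanol | OCC1=C(O[Si](CC)(CC)CC)[C@@H](CC=C)[C@H](CCO[Si](C)(C)C(C)(C)C)[C@@](C)(CCC=C(C)C)C=C1 | intermediate
21 | (5S,6S,7S)-6-[2-(tert-butyldimethylsilyloxy)ethyl]-2-(hydroxymethyl)-5-methyl-5-(4-methylpent-3-en-1-yl)-7-(prop-2-en-1-yl)cyclohept-2-en-1-one | OCC1=CC[C@](C)(CCC=C(C)C)[C@@H](CCO[Si](C)(C)C(C)(C)C)[C@H](CC=C)C1=O | intermediate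
22 | (5S,6S,7S)-6-[2-(tert-butyldimethylsilyloxy)ethyl]-2-[(tert-butyldiphenylsilyloxy)methyl]-5-methyl-5-(4-methylpent-3-en-1-yl)-7-(prop-2-en-1-yl)cyclohept-2-en-1-one | CC(C)(C)[Si](OCC1=CC[C@](C)(CCC=C(C)C)[C@@H](CCO[Si](C)(C)C(C)(C)C)[C@H](CC=C)C1=O)(c1ccccc1)c1ccccc1 | intermediate
23 | (5S,6S,7S)-6-[2-(tert-butyldimethylsilyloxy)ethyl]-2-[(tert-butyldiphenylsilyloxy)methyl]-5-methyl-5-(4-methylpent-3-en-1-yl)-7-(2-oxopropyl)cyclohept-2-en-1-one | CC(C)(C)[Si](OCC1=CC[C@](C)(CCC=C(C)C)[C@@H](CCO[Si](C)(C)C(C)(C)C)[C@H](CC(C)=O)C1=O)(c1ccccc1)c1ccccc1 | intermediate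
24 | (5S,6S,7S)-2-[(tert-butyldiphenylsilyloxy)methyl]-6-(2-hydroxyethyl)-5-methyl-5-(4-methylpent-3-en-1-yl)-7-(2-oxopropyl)cyclohept-2-en-1-one | CC(C)(C)[Si](OCC1=CC[C@](C)(CCC=C(C)C)[C@@H](CCO)[C@H](CC(C)=O)C1=O)(c1ccccc1)c1ccccc1 | intermediate
25 | (5S,6S,7S)-2-[(tert-butyldiphenylsilyloxy)methyl]-5-methyl-5-(4-methylpent-3-en-1-yl)-6-(2-oxoethyl)-7-(2-oxopropyl)cyclohept-2-en-1-one | CC(C)(C)[Si](OCC1=CC[C@](C)(CCC=C(C)C)[C@@H](CC=O)[C@H](CC(C)=O)C1=O)(c1ccccc1)c1ccccc1 | intermediate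
26 | 3-methylbut-2-enoic acid (senecioic acid) | CC(C)=CC(=O)O | starting material
27 | 3-methylbut-2-enoic anhydride (senecioic anhydride) | CC(C)=CC(=O)OC(=O)C=C(C)C | intermediate
28 | (E)-2-[(1S,2S,7S)-5-[(tert-butyldiphenylsilyloxy)methyl]-2-methyl-2-(4-methylpent-3-en-1-yl)-6-oxo-7-(2-oxopropyl)cyclohept-4-en-1-yl]ethenyl 3-methylbut-2-enoate | CC(C)(C)[Si](OCC1=CC[C@](C)(CCC=C(C)C)[C@@H](/C=C/OC(=O)C=C(C)C)[C@H](CC(C)=O)C1=O)(c1ccccc1)c1ccccc1 | intermediate
29 | (E)-2-[(1S,2S,7S)-5-(hydroxymethyl)-2-methyl-2-(4-methylpent-3-en-1-yl)-6-oxo-7-(2-oxopropyl)cyclohept-4-en-1-yl]ethenyl 3-methylbut-2-enoate | OCC1=CC[C@](C)(CCC=C(C)C)[C@@H](/C=C/OC(=O)C=C(C)C)[C@H](CC(C)=O)C1=O | intermediate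
30 | (E)-2-[(1S,2S,7S)-2-[(E)-4-hydroperoxy-4-methylpent-2-en-1-yl]-5-(hydroxymethyl)-2-methyl-6-oxo-7-(2-oxopropyl)cyclohept-4-en-1-yl]ethenyl 3-methylbut-2-enoate (CNP0283385.2) | OCC1=CC[C@](C)(C/C=C/C(C)(C)OO)[C@@H](/C=C/OC(=O)C=C(C)C)[C@H](CC(C)=O)C1=O | target

**Step count and risks**

Total steps: 18. Longest linear sequence: 18 steps (1 → 30); compounds 3, 9, 12, 15 and 26 are used as purchased.

Steps most likely to fail:

Step 8 (key step). Bond formation at C4, which is flanked by the quaternary C5, may be slow, so that protodesilylation of the enol ether, or silyl transfer within the zwitterion to an open-chain β-(2-oxocyclopentyl)acrylate, overtakes closure of the four-membered ring. The fallback is the neutral enamine version of the two-carbon enlargement. It sets out from 14. Methanolysis of the enol ether (K2CO3, MeOH, 0 °C) gives (2S,3S,4S)-2-allyl-3-[2-(tert-butyldimethylsilyloxy)ethyl]-4-methyl-4-(4-methylpent-3-en-1-yl)cyclopentan-1-one F1. Condensation with pyrrolidine (cat. TsOH, toluene, water separator) gives the less substituted enamine 1-[(3R,4S,5S)-5-allyl-4-[2-(tert-butyldimethylsilyloxy)ethyl]-3-methyl-3-(4-methylpent-3-en-1-yl)cyclopent-1-en-1-yl]pyrrolidine F2, whose double bond lies toward C4 because C7 carries the allyl group. With methyl propiolate 15 (MeCN, 0 °C → rt), thermal cycloaddition and spontaneous ring opening give the dienamine methyl (3S,4S,5S)-3-allyl-4-[2-(tert-butyldimethylsilyloxy)ethyl]-5-methyl-5-(4-methylpent-3-en-1-yl)-2-(pyrrolidin-1-yl)cyclohepta-1,6-diene-1-carboxylate F3. Hydrolysis (aq. AcOH, THF) comes back to the route at 18.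

Step 11. The enol(ate) set free next to the hydroxymethyl group may expel the oxygen by vinylogous β-elimination to a 2-methylene dienone, or the C3=C4 double bond may not move fully into conjugation. In the fallback the hydroxymethyl group is attached by cross-coupling instead of being derived from the ester. It sets out from 18. Saponification and decarboxylation (LiOH, THF/H2O, 40 °C; then AcOH, 50 °C; DBU to complete conjugation) give (5S,6S,7S)-6-[2-(tert-butyldimethylsilyloxy)ethyl]-5-methyl-5-(4-methylpent-3-en-1-yl)-7-(prop-2-en-1-yl)cyclohept-2-en-1-one F4. α-Iodination (I2, pyridine, CH2Cl2) gives (5S,6S,7S)-6-[2-(tert-butyldimethylsilyloxy)ethyl]-2-iodo-5-methyl-5-(4-methylpent-3-en-1-yl)-7-(prop-2-en-1-yl)cyclohept-2-en-1-one F5. Stille coupling with (tributylstannyl)methanol (Pd2(dba)3, AsPh3, CuI, NMP, 50 °C) comes back to the route at 21.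

Step 16. Under the amine base the aldehyde and the methyl ketone of 25 may undergo intramolecular aldol reaction (five-membered ring closure) faster than the enol is acylated; in addition E/Z control may be poor and the acyl donor may lose conjugation through a vinylketene. In the fallback the enol ester is made before the methyl ketone exists. It sets out from 22. Cleavage of the TBS ether (CSA, MeOH/CH2Cl2, 0 °C) gives (5S,6S,7S)-2-[(tert-butyldiphenylsilyloxy)methyl]-6-(2-hydroxyethyl)-5-methyl-5-(4-methylpent-3-en-1-yl)-7-(prop-2-en-1-yl)cyclohept-2-en-1-one F6. Dess–Martin oxidation gives (5S,6S,7S)-2-[(tert-butyldiphenylsilyloxy)methyl]-5-methyl-5-(4-methylpent-3-en-1-yl)-6-(2-oxoethyl)-7-(prop-2-en-1-yl)cyclohept-2-en-1-one F7. Acylation as in step 16 gives (E)-2-[(1S,2S,7S)-5-[(tert-butyldiphenylsilyloxy)methyl]-2-methyl-2-(4-methylpent-3-en-1-yl)-6-oxo-7-(prop-2-en-1-yl)cyclohept-4-en-1-yl]ethenyl 3-methylbut-2-enoate F8. Tsuji–Wacker oxidation of F8 (PdCl2, CuCl, O2, DMF/H2O) comes back to the route at 28.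

**Further compounds**

F1 | step 8 | (2S,3S,4S)-2-allyl-3-[2-(tert-butyldimethylsilyloxy)ethyl]-4-methyl-4-(4-methylpent-3-en-1-yl)cyclopentan-1-one | O=C1C[C@](C)(CCC=C(C)C)[C@@H](CCO[Si](C)(C)C(C)(C)C)[C@@H]1CC=C
F2 | step 8 | 1-[(3R,4S,5S)-5-allyl-4-[2-(tert-butyldimethylsilyloxy)ethyl]-3-methyl-3-(4-methylpent-3-en-1-yl)cyclopent-1-en-1-yl]pyrrolidine | N1(CCCC1)C2=C[C@](C)(CCC=C(C)C)[C@@H](CCO[Si](C)(C)C(C)(C)C)[C@@H]2CC=C
F3 | step 8 | methyl (3S,4S,5S)-3-allyl-4-[2-(tert-butyldimethylsilyloxy)ethyl]-5-methyl-5-(4-methylpent-3-en-1-yl)-2-(pyrrolidin-1-yl)cyclohepta-1,6-diene-1-carboxylate | COC(=O)C1=C(N2CCCC2)[C@@H](CC=C)[C@H](CCO[Si](C)(C)C(C)(C)C)[C@@](C)(CCC=C(C)C)C=C1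
F4 | step 11 | (5S,6S,7S)-6-[2-(tert-butyldimethylsilyloxy)ethyl]-5-methyl-5-(4-methylpent-3-en-1-yl)-7-(prop-2-en-1-yl)cyclohept-2-en-1-one | O=C1C=CC[C@](C)(CCC=C(C)C)[C@@H](CCO[Si](C)(C)C(C)(C)C)[C@@H]1CC=C
F5 | step 11 | (5S,6S,7S)-6-[2-(tert-butyldimethylsilyloxy)ethyl]-2-iodo-5-methyl-5-(4-methylpent-3-en-1-yl)-7-(prop-2-en-1-yl)cyclohept-2-en-1-one | O=C1C(I)=CC[C@](C)(CCC=C(C)C)[C@@H](CCO[Si](C)(C)C(C)(C)C)[C@@H]1CC=C
F6 | step 16 | (5S,6S,7S)-2-[(tert-butyldiphenylsilyloxy)methyl]-6-(2-hydroxyethyl)-5-methyl-5-(4-methylpent-3-en-1-yl)-7-(prop-2-en-1-yl)cyclohept-2-en-1-one | CC(C)(C)[Si](OCC1=CC[C@](C)(CCC=C(C)C)[C@@H](CCO)[C@H](CC=C)C1=O)(c1ccccc1)c1ccccc1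
F7 | step 16 | (5S,6S,7S)-2-[(tert-butyldiphenylsilyloxy)methyl]-5-methyl-5-(4-methylpent-3-en-1-yl)-6-(2-oxoethyl)-7-(prop-2-en-1-yl)cyclohept-2-en-1-one | CC(C)(C)[Si](OCC1=CC[C@](C)(CCC=C(C)C)[C@@H](CC=O)[C@H](CC=C)C1=O)(c1ccccc1)c1ccccc1
F8 | step 16 | (E)-2-[(1S,2S,7S)-5-[(tert-butyldiphenylsilyloxy)methyl]-2-methyl-2-(4-methylpent-3-en-1-yl)-6-oxo-7-(prop-2-en-1-yl)cyclohept-4-en-1-yl]ethenyl 3-methylbut-2-enoate | CC(C)(C)[Si](OCC1=CC[C@](C)(CCC=C(C)C)[C@@H](/C=C/OC(=O)C=C(C)C)[C@H](CC=C)C1=O)(c1ccccc1)c1ccccc1
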